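**Plan**

1. Retrosynthesis: the four O–MOM bonds are cut first, then C6–C1' of the side chain (Heck, to (S)-β-citronellene). Next C2–C3 and C4–C4a of ring C are cut together, leading to an α-aryloxy diazoketone in which C3 still sits on C4 as CHN2. Last come C3 itself (diazomethane) and the O1–C2 ether bond (carbene O–H insertion of an aryl diazoacetate into a phenol).
2. Forward: ring A enters as 4-bromo-3,5-bis(methoxymethoxy)phenol and ring B as a diazo ester; they are joined at O1–C2 and the acid is extended to the diazoketone. Ring C then forms in one operation by Wolff shift of C2 onto C3 and acylation of C4a by the ketene carbon C4; the C10 chain is attached at C6 and the phenols are freed.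
3. Enabling feature: the C3–C4 unit of ring C lies between C2, a benzylic O1-bearing stereocentre that can migrate with retention, and C4a of ring A. Ring A is 1,3,5-trioxygenated (O1, O5, O7), hence strongly nucleophilic, and locally symmetric about the O1–C8a···C6 axis, so C4a and C8 are identical and the 6- versus 8-substitution problem does not arise.
4. Stereochemistry: C2 is set (R in the ester) by the chiral palladium catalyst of step 5 and carried with retention through the 1,2-shift; it is named S in the flavanone only because substituent priorities change. C3' comes from (S)-β-citronellene, and the E alkene from syn-insertion/syn-elimination in the Heck reaction.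

Key step: step 8

Remark: the sense of induction of the spiro-bis(oxazoline) ligand in step 5 is assumed by analogy with simpler phenols (the mirror-image ligand is used if it proves opposite), and (S)-β-citronellene is taken as a commercial, enantiopure material.

**Step 1**
Reactants: 1 2-bromobenzene-1,3-diol (2-bromoresorcinol)
Product: 2 2-bromo-1,3-bis(methoxymethoxy)benzene
Conditions: MOMCl (2.6 equiv), i-Pr2NEt (3 equiv), CH2Cl2, 0 °C → rt
Reagents that add atoms: chloromethyl methyl ether, COCCl
Why: Williamson-type O-alkylation of both phenols by the reactive α-chloro ether should give the bis-acetal, whose small MOM groups keep ring A electron-rich and leave room around the bromide.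

**Step 2**
Reactants: 2 2-bromo-1,3-bis(methoxymethoxy)benzene
Product: 4 4-bromo-3,5-bis(methoxymethoxy)phenol, via aryl pinacol boronate 3 (not isolated)
Conditions: [Ir(OMe)(cod)]2 (1.5 mol %), 4,4'-di-tert-butyl-2,2'-bipyridine (3 mol %), B2pin2 (1.0 equiv), THF, 65 °C; then 30% aq. H2O2, aq. NaOH, 0 °C
Reagents that add atoms: bis(pinacolato)diboron, CC1(C)OB(OC1(C)C)B1OC(C)(C)C(C)(C)O1 (boryl group of intermediate 3 only); hydrogen peroxide, OO (the phenol oxygen)
Why: sterically controlled iridium-catalysed aromatic C–H borylation should occur only at C5, the one C–H not ortho to a substituent, and oxidation of the C–B bond then gives the phenol para to bromine (C–H borylation/oxidation).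

**Step 3**
Reactants: 5 methyl 2-(3,4-dihydroxyphenyl)acetate
Product: 6 methyl 2-[3,4-bis(methoxymethoxy)phenyl]acetate
Conditions: MOMCl (2.6 equiv), i-Pr2NEt (3 equiv), CH2Cl2, 0 °C → rt
Reagents that add atoms: chloromethyl methyl ether, COCCl
Why: Williamson-type acetalisation of the catechol under a mild amine base should leave the ester and its benzylic CH2 untouched.

**Step 4**
Reactants: 6 methyl 2-[3,4-bis(methoxymethoxy)phenyl]acetate
Product: 7 methyl 2-diazo-2-[3,4-bis(methoxymethoxy)phenyl]acetate
Conditions: 4-acetamidobenzenesulfonyl azide (1.3 equiv), DBU (1.5 equiv), MeCN, 0 °C → rt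
Reagents that add atoms: 4-acetamidobenzenesulfonyl azide, CC(=O)Nc1ccc(cc1)S(=O)(=O)N=[N+]=[N-]
Why: Regitz diazo transfer to the DBU-generated aryl acetate enolate is the standard entry to aryl diazoacetates and tolerates the electron-rich ring.

**Step 5**
Reactants: 4 4-bromo-3,5-bis(methoxymethoxy)phenol; 7 methyl 2-diazo-2-[3,4-bis(methoxymethoxy)phenyl]acetate
Product: 8 methyl (2R)-2-[4-bromo-3,5-bis(methoxymethoxy)phenoxy]-2-[3,4-bis(methoxymethoxy)phenyl]acetate
Conditions: Pd(PhCN)2Cl2 (5 mol %), chiral spirobiindane bis(oxazoline) ligand (6 mol %), NaB[3,5-(CF3)2C6H3]4 (12 mol %), 5 Å MS, CHCl3, 25 °C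
Reagents that add atoms: none
Why: enantioselective carbene O–H insertion, in which the electrophilic palladium carbene is trapped by the unhindered phenol oxygen and the resulting ylide is protonated inside the chiral ligand pocket, should set the stereocentre (future C2) as R while the aryl bromide stays inert to the divalent palladium catalyst.

**Step 6**
Reactants: 8 methyl (2R)-2-[4-bromo-3,5-bis(methoxymethoxy)phenoxy]-2-[3,4-bis(methoxymethoxy)phenyl]acetate
Product: 9 (2R)-2-[4-bromo-3,5-bis(methoxymethoxy)phenoxy]-2-[3,4-bis(methoxymethoxy)phenyl]acetic acid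
Conditions: Me3SnOH (4 equiv), ClCH2CH2Cl, 70 °C; then 0.1 M aq. HCl (work-up)
Reagents that add atoms: trimethyltin hydroxide, C[Sn](C)(C)O
Why: ester cleavage by trimethyltin hydroxide is an essentially neutral acyl substitution that should avoid enolisation of the acidic α-aryloxy benzylic C–H, so the stereocentre is kept.

**Step 7**
Reactants: 9 (2R)-2-[4-bromo-3,5-bis(methoxymethoxy)phenoxy]-2-[3,4-bis(methoxymethoxy)phenyl]acetic acid
Product: 11 (1R)-1-[4-bromo-3,5-bis(methoxymethoxy)phenoxy]-3-diazo-1-[3,4-bis(methoxymethoxy)phenyl]propan-2-one, via acid chloride 10 (not isolated)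
Conditions: 1-chloro-N,N,2-trimethylprop-1-en-1-amine (1.1 equiv), CH2Cl2, 0 °C; then CH2N2 (3 equiv), Et2O, 0 °C
Reagents that add atoms: 1-chloro-N,N,2-trimethylprop-1-en-1-amine, CC(C)=C(Cl)N(C)C (chlorine of intermediate 10 only); diazomethane, C=[N+]=[N-]
Why: this is the first half of an Arndt–Eistert sequence, in which the α-chloroenamine makes the acid chloride without HCl or amine base (so no MOM loss, no ketene formation and no racemisation) and immediate C-acylation of diazomethane, whose excess takes up HCl, should give the diazoketone before the acid chloride can acylate ring A.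

**Step 8**
Reactants: 11 (1R)-1-[4-bromo-3,5-bis(methoxymethoxy)phenoxy]-3-diazo-1-[3,4-bis(methoxymethoxy)phenyl]propan-2-one
Product: 13 (2S)-6-bromo-2-[3,4-bis(methoxymethoxy)phenyl]-5,7-bis(methoxymethoxy)-2,3-dihydro-4H-chromen-4-one, via ketene 12 (not isolated)
Conditions: hν (405 nm LED), CH2Cl2 (5 mM), −20 °C; then Sc(OTf)3 (5 mol %, in MeCN), −20 → 20 °C
Reagents that add atoms: none
Why: Proposed new method: direct excitation of the diazoketone expels N2 while C2 shifts from the old carbonyl carbon to the diazo carbon (Wolff rearrangement, making C2–C3), and the ketene 12 so formed, once its oxygen is bound by Sc(OTf)3, is attacked at the sp carbon C4 by the ortho carbon C4a of ring A (making C4–C4a), after which loss of the arenium proton and ketonisation of the enolate give 13. The closest known reaction types are the photochemical Wolff step of the Arndt–Eistert homologation, in which an α-stereocentre migrates with retention, and the Lewis-acid Friedel–Crafts acylation of arenes by ketenes; their union in one ring-forming cascade on an α-aryloxy diazoketone is the part without precedent. Ring C closes in a 6-exo-dig manner, C4a approaching C4 in the ketene plane with the C4=O π bond outside the new ring. No new stereocentre arises: C2 keeps the configuration of 11 because the 1,2-shift is suprafacial and concerted and because nothing in the neutral, base-free medium can enolise or ionise C2 (R in 11 becomes S in 13 only through the change in substituent priority). The step needs the Wolff shift to outrun attack of a free carbene on ring A, which would give a chroman-3-one, and this is served by metal-free irradiation of the s-Z conformer and by adding the Lewis acid only after the diazo compound is gone; it also needs a single acylation site, which the substrate provides because C4a and C8 of ring A are equivalent (each ortho to O1 and ortho or para to both OMOM groups) and C6 is blocked by bromine.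

**Step 9**
Reactants: 13 (2S)-6-bromo-2-[3,4-bis(methoxymethoxy)phenyl]-5,7-bis(methoxymethoxy)-2,3-dihydro-4H-chromen-4-one; 14 (3S)-3,7-dimethylocta-1,6-diene ((S)-β-citronellene)
Product: 15 (2S)-2-[3,4-bis(methoxymethoxy)phenyl]-6-[(1E,3S)-3,7-dimethylocta-1,6-dien-1-yl]-5,7-bis(methoxymethoxy)-2,3-dihydro-4H-chromen-4-one
Conditions: Pd[P(t-Bu)3]2 (5 mol %), Cy2NMe (1.5 equiv), 14 (3 equiv), 1,4-dioxane, 70 °C
Reagents that add atoms: none
Why: in this Mizoroki–Heck reaction the bulky monophosphine zerovalent palladium catalyst should insert into the hindered, electron-rich C6–Br bond, and syn-carbopalladation at the terminal CH2 followed by syn-β-hydride elimination towards the benzylic carbon should give the E-styrene, the allylic methyl branch disfavouring both internal arylation and elimination towards C3', the trisubstituted alkene being inert and the hindered amine too weak a base to open ring C.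

**Step 10**
Reactants: 15 (2S)-2-[3,4-bis(methoxymethoxy)phenyl]-6-[(1E,3S)-3,7-dimethylocta-1,6-dien-1-yl]-5,7-bis(methoxymethoxy)-2,3-dihydro-4H-chromen-4-one
Product: 17 (2S)-2-(3,4-dihydroxyphenyl)-6-[(1E,3S)-3,7-dimethylocta-1,6-dien-1-yl]-5,7-dihydroxy-2,3-dihydro-4H-chromen-4-one, via tetrakis(trimethylsilyl) ether 16 (not isolated)
Conditions: TMSOTf (8 equiv), 2,2'-bipyridyl (12 equiv), MeCN, 0 °C → rt; then H2O
Reagents that add atoms: trimethylsilyl trifluoromethanesulfonate, C[Si](C)(C)OS(=O)(=O)C(F)(F)F (silyl groups of intermediate 16 only; none remain in 17)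
Why: silyl triflate buffered by bipyridyl should convert each aryl MOM ether into the aryl silyl ether, which water hydrolyses on work-up, so that no protic acid reaches the electron-rich styrene or the trisubstituted alkene and no base reaches the C2 stereocentre (non-acidic acetal cleavage).

**Compound list**

1 | 2-bromobenzene-1,3-diol | Oc1cccc(O)c1Br | starting material
2 | 2-bromo-1,3-bis(methoxymethoxy)benzene | COCOc1cccc(OCOC)c1Br | intermediate
3 | 2-[4-bromo-3,5-bis(methoxymethoxy)phenyl]-4,4,5,5-tetramethyl-1,3,2-dioxaborolane | COCOc1cc(cc(OCOC)c1Br)B1OC(C)(C)C(C)(C)O1 | intermediate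
4 | 4-bromo-3,5-bis(methoxymethoxy)phenol | COCOc1cc(O)cc(OCOC)c1Br | intermediate
5 | methyl 2-(3,4-dihydroxyphenyl)acetate | COC(=O)Cc1ccc(O)c(O)c1 | starting material
6 | methyl 2-[3,4-bis(methoxymethoxy)phenyl]acetate | COC(=O)Cc1ccc(OCOC)c(OCOC)c1 | intermediate
7 | methyl 2-diazo-2-[3,4-bis(methoxymethoxy)phenyl]acetate | COC(=O)C(=[N+]=[N-])c1ccc(OCOC)c(OCOC)c1 | intermediate
8 | methyl (2R)-2-[4-bromo-3,5-bis(methoxymethoxy)phenoxy]-2-[3,4-bis(methoxymethoxy)phenyl]acetate | COC(=O)[C@@H](c1ccc(OCOC)c(OCOC)c1)Oc1cc(OCOC)c(Br)c(OCOC)c1 | intermediate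
9 | (2R)-2-[4-bromo-3,5-bis(methoxymethoxy)phenoxy]-2-[3,4-bis(methoxymethoxy)phenyl]acetic acid | OC(=O)[C@@H](c1ccc(OCOC)c(OCOC)c1)Oc1cc(OCOC)c(Br)c(OCOC)c1 | intermediate
10 | (2R)-2-[4-bromo-3,5-bis(methoxymethoxy)phenoxy]-2-[3,4-bis(methoxymethoxy)phenyl]acetyl chloride | ClC(=O)[C@@H](c1ccc(OCOC)c(OCOC)c1)Oc1cc(OCOC)c(Br)c(OCOC)c1 | intermediate
11 | (1R)-1-[4-bromo-3,5-bis(methoxymethoxy)phenoxy]-3-diazo-1-[3,4-bis(methoxymethoxy)phenyl]propan-2-one | [N-]=[N+]=CC(=O)[C@@H](c1ccc(OCOC)c(OCOC)c1)Oc1cc(OCOC)c(Br)c(OCOC)c1 | intermediate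
12 | (3S)-3-[4-bromo-3,5-bis(methoxymethoxy)phenoxy]-3-[3,4-bis(methoxymethoxy)phenyl]prop-1-en-1-one (ketene) | O=C=C[C@@H](c1ccc(OCOC)c(OCOC)c1)Oc1cc(OCOC)c(Br)c(OCOC)c1 | intermediate
13 | (2S)-6-bromo-2-[3,4-bis(methoxymethoxy)phenyl]-5,7-bis(methoxymethoxy)-2,3-dihydro-4H-chromen-4-one | Brc1c(OCOC)cc2c(c1OCOC)C(=O)C[C@@H](c1ccc(OCOC)c(OCOC)c1)O2 | intermediate
14 | (3S)-3,7-dimethylocta-1,6-diene ((S)-β-citronellene) | CC(C)=CCC[C@H](C)C=C | starting material
15 | (2S)-2-[3,4-bis(methoxymethoxy)phenyl]-6-[(1E,3S)-3,7-dimethylocta-1,6-dien-1-yl]-5,7-bis(methoxymethoxy)-2,3-dihydro-4H-chromen-4-one | CC(C)=CCC[C@H](C)/C=C/c1c(OCOC)cc2c(c1OCOC)C(=O)C[C@@H](c1ccc(OCOC)c(OCOC)c1)O2 | intermediate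
16 | (2S)-2-[3,4-bis(trimethylsilyloxy)phenyl]-6-[(1E,3S)-3,7-dimethylocta-1,6-dien-1-yl]-5,7-bis(trimethylsilyloxy)-2,3-dihydro-4H-chromen-4-one | CC(C)=CCC[C@H](C)/C=C/c1c(O[Si](C)(C)C)cc2c(c1O[Si](C)(C)C)C(=O)C[C@@H](c1ccc(O[Si](C)(C)C)c(O[Si](C)(C)C)c1)O2 | intermediate
17 | (2S)-2-(3,4-dihydroxyphenyl)-6-[(1E,3S)-3,7-dimethylocta-1,6-dien-1-yl]-5,7-dihydroxy-2,3-dihydro-4H-chromen-4-one | CC(C)=CCC[C@H](C)/C=C/c1c(O)cc2c(c1O)C(=O)C[C@@H](c1ccc(O)c(O)c1)O2 | target

**Totals**

Total step count: 10. Longest linear sequence: 8 steps (steps 1, 2, 5–10, or equally steps 3, 4, 5–10).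

**Steps most likely to fail**

Step 8 (Proposed new method). The ketene may not acylate ring A fast enough and be lost to dimerisation or adventitious hydration, or some free carbene may attack ring A directly. Fallback in known chemistry, from 11 back to 13: irradiation of 11 (405 nm) in THF/H2O traps the ketene with water in an ordinary Arndt–Eistert homologation. This gives (3S)-3-[4-bromo-3,5-bis(methoxymethoxy)phenoxy]-3-[3,4-bis(methoxymethoxy)phenyl]propanoic acid F1, again with retention at the migrating carbon. Treatment with trifluoroacetic anhydride in CH2Cl2 at 0 °C converts it into the mixed (3S)-3-aryloxy-3-arylpropanoic trifluoroacetic anhydride F2, which should close onto the activated C4a by classical intramolecular Friedel–Crafts acylation to give 13.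

Step 9. β-Hydride elimination towards C3', or re-addition of palladium hydride and chain walking, would move the double bond out of conjugation and scramble the C3' stereocentre. The amine base at 70 °C could also open ring C reversibly and erode C2. Fallback, from 14 and 13 back to 15: the alkene geometry and position are fixed before the coupling. A palladium-catalysed boryl-Heck reaction of 14 (B-chlorocatecholborane, Pd2(dba)3, a bulky electron-rich phosphine, Et3N) should give 2-[(1E,3S)-3,7-dimethylocta-1,6-dien-1-yl]-1,3,2-benzodioxaborole F3. Exchange with pinacol gives 2-[(1E,3S)-3,7-dimethylocta-1,6-dien-1-yl]-4,4,5,5-tetramethyl-1,3,2-dioxaborolane F4. Suzuki–Miyaura coupling of F4 with 13 (Pd(OAc)2, 2-dicyclohexylphosphino-2',6'-dimethoxybiphenyl, K3PO4, THF/H2O, 40 °C) then gives 15 with the E geometry carried over from the boronate.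

Step 5. Facial selectivity in the proton transfer may be poor on this pair of electron-rich partners, or the carbene may alkylate the activated phenol ring at carbon instead of inserting into O–H. Fallback, from 4 and 7 back to 9: the ether is made without asymmetric induction and the acid is resolved. Rh2(OAc)4-catalysed O–H insertion gives racemic methyl 2-[4-bromo-3,5-bis(methoxymethoxy)phenoxy]-2-[3,4-bis(methoxymethoxy)phenyl]acetate F5. Hydrolysis with Me3SnOH gives the racemic 2-[4-bromo-3,5-bis(methoxymethoxy)phenoxy]-2-[3,4-bis(methoxymethoxy)phenyl]acetic acid F6. Fractional crystallisation with 1-phenylethylamine (whichever enantiomer lets the salt of the R acid crystallise) should separate the 1-phenylethylammonium salt of the (2R)-acid F7 from the 1-phenylethylammonium salt of the (2S)-acid F8, which stays in the mother liquor. Mild acidification of F7 gives 9.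

**Further compounds**

F1 | step 8 | (3S)-3-[4-bromo-3,5-bis(methoxymethoxy)phenoxy]-3-[3,4-bis(methoxymethoxy)phenyl]propanoic acid | OC(=O)C[C@@H](c1ccc(OCOC)c(OCOC)c1)Oc1cc(OCOC)c(Br)c(OCOC)c1
F2 | step 8 | (3S)-3-[4-bromo-3,5-bis(methoxymethoxy)phenoxy]-3-[3,4-bis(methoxymethoxy)phenyl]propanoic trifluoroacetic anhydride | O=C(C[C@@H](c1ccc(OCOC)c(OCOC)c1)Oc1cc(OCOC)c(Br)c(OCOC)c1)OC(=O)C(F)(F)F
F3 | step 9 | 2-[(1E,3S)-3,7-dimethylocta-1,6-dien-1-yl]-1,3,2-benzodioxaborole | CC(C)=CCC[C@H](C)/C=C/B1Oc2ccccc2O1
F4 | step 9 | 2-[(1E,3S)-3,7-dimethylocta-1,6-dien-1-yl]-4,4,5,5-tetramethyl-1,3,2-dioxaborolane | CC(C)=CCC[C@H](C)/C=C/B1OC(C)(C)C(C)(C)O1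
F5 | step 5 | racemic methyl 2-[4-bromo-3,5-bis(methoxymethoxy)phenoxy]-2-[3,4-bis(methoxymethoxy)phenyl]acetate | COC(=O)C(c1ccc(OCOC)c(OCOC)c1)Oc1cc(OCOC)c(Br)c(OCOC)c1
F6 | step 5 | racemic 2-[4-bromo-3,5-bis(methoxymethoxy)phenoxy]-2-[3,4-bis(methoxymethoxy)phenyl]acetic acid | OC(=O)C(c1ccc(OCOC)c(OCOC)c1)Oc1cc(OCOC)c(Br)c(OCOC)c1
F7 | step 5 | 1-phenylethylammonium (2R)-2-[4-bromo-3,5-bis(methoxymethoxy)phenoxy]-2-[3,4-bis(methoxymethoxy)phenyl]acetate (the structures of F7 and F8 do not show the hand of the amine) | [O-]C(=O)[C@@H](c1ccc(OCOC)c(OCOC)c1)Oc1cc(OCOC)c(Br)c(OCOC)c1.CC([NH3+])c1ccccc1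
F8 | step 5 | 1-phenylethylammonium (2S)-2-[4-bromo-3,5-bis(methoxymethoxy)phenoxy]-2-[3,4-bis(methoxymethoxy)phenyl]acetate | [O-]C(=O)[C@H](c1ccc(OCOC)c(OCOC)c1)Oc1cc(OCOC)c(Br)c(OCOC)c1.CC([NH3+])c1ccccc1
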